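## Retrosynthetic overview

Germacrane numbering is used: the lactone sits on C7/C8, C1=C10 carries C14, C4=C5 carries C15.

1. Target 39 ⇐ desilylation and α-methylenation of macrolactone 34; the ten-membered ring (formed last) ⇐ ring-closing metathesis at C1=C10 of diene 33.
2. 33 ⇐ Negishi sp3–sp2 coupling (C5–C6) of lactone iodide 22 with (Z)-vinyl iodide 31, which already carries the protected C15 ester (from propargyl alcohol, a butenyl Grignard reagent and acid 25).
3. 22 ⇐ butenolide 16 by anti conjugate addition of a hydroxymethyl anion equivalent (C6; C8 controls C7), Tamao oxidation and iodination.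
4. 16 (γ-lactone, formed first) ⇐ (S)-epichlorohydrin (C8) + vinyl cuprate from 2-bromoallyl alcohol (C9, C10, C14) + (phenylselanyl)acetic acid (C11, C12).

Assumption: the SMILES is read as the (7R,8S) trans-fused 12,8-olide with C1=C10 ring-cis (E by the sequence rules) and C4=C5 ring-trans (Z by the sequence rules).

## Route

Step 1
Reactants: 1 2-bromoprop-2-en-1-ol
Product: 2 [(2-bromoprop-2-en-1-yl)oxy](tert-butyl)dimethylsilane
Conditions: TBSCl, imidazole, CH2Cl2, 0 °C → rt
Reagents that add atoms: tert-butyldimethylsilyl chloride, CC(C)(C)[Si](C)(C)Cl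
Why: Silyl ether formation masks the C14 hydroxyl for the organometallic steps that follow.

Step 2
Reactants: 2 [(2-bromoprop-2-en-1-yl)oxy](tert-butyl)dimethylsilane; 3 (S)-2-(chloromethyl)oxirane
Product: 7 tert-butyldimethyl({2-[(2S)-oxiran-2-ylmethyl]prop-2-en-1-yl}oxy)silane, via vinyllithium 4 (not isolated), via lithium divinylcuprate 5 (not isolated), via chlorohydrin 6 (not isolated)
Conditions: 2 (2.2 equiv), t-BuLi (4.4 equiv), Et2O, −78 °C; CuI (1.1 equiv), −78 → −40 °C; 3 (1.0 equiv), −78 → −20 °C; NH4Cl (aq); crude 6 in MeOH, 2 M NaOH (aq), 0 °C → rt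
Reagents that add atoms: none
Why: Bromine–lithium exchange and Gilman cuprate formation are followed by SN2 opening of the epoxide at its CH2 terminus and Williamson-type closure of the chlorohydrin, so the C8 stereocentre of (S)-epichlorohydrin is carried over untouched as the (S)-epoxide.

Step 3
Reactants: 8 diphenyl diselenide; 9 bromoacetic acid
Product: 11 2-(phenylselanyl)acetic acid, via sodium benzeneselenolate 10 (not isolated)
Conditions: NaBH4, EtOH, 0 °C → rt; BrCH2CO2H/NaOH (aq), rt; HCl (aq)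
Reagents that add atoms: none
Why: Reductive cleavage of the Se–Se bond gives a selenolate that displaces bromide from bromoacetate (SN2).

Step 4
Reactants: 7 tert-butyldimethyl({2-[(2S)-oxiran-2-ylmethyl]prop-2-en-1-yl}oxy)silane; 11 2-(phenylselanyl)acetic acid
Product: 14 (5S)-5-(2-{[(tert-butyldimethylsilyl)oxy]methyl}prop-2-en-1-yl)-3-(phenylselanyl)oxolan-2-one (both C3 epimers), via dilithio dianion 12 (not isolated), via hydroxy acid 13 (not isolated)
Conditions: 11, LiN(i-Pr)2 (LDA, 2.1 equiv), THF, −78 → 0 °C; 7, 0 °C → rt; 1 M HCl to pH 3, 0 °C; PPTS (cat.), PhH, 60 °C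
Reagents that add atoms: none
Why: The carboxylate α-carbanion opens the terminal epoxide at CH2 (SN2) and the γ-hydroxy acid lactonises under mild acid, leaving the C8–O bond and its configuration intact.

Step 5
Reactants: 14 (5S)-5-(2-{[(tert-butyldimethylsilyl)oxy]methyl}prop-2-en-1-yl)-3-(phenylselanyl)oxolan-2-one
Product: 16 (5S)-5-(2-{[(tert-butyldimethylsilyl)oxy]methyl}prop-2-en-1-yl)furan-2(5H)-one, via selenoxide 15 (not isolated)
Conditions: NaIO4, NaHCO3, MeOH/THF/H2O, 0 °C → rt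
Reagents that add atoms: none
Why: Selenide oxidation and selenoxide syn-elimination can only use the ring β-hydrogens and so give the conjugated butenolide at room temperature, without epoxidising the side-chain alkene or epimerising C8.

Step 6
Reactants: 17 chloro(chloromethyl)dimethylsilane
Product: 18 (chloromethyl)dimethyl(propan-2-yloxy)silane
Conditions: i-PrOH, Et3N, Et2O, 0 °C → rt; distillation
Reagents that add atoms: propan-2-ol, CC(C)O
Why: Alcoholysis of the Si–Cl bond (nucleophilic substitution at silicon) gives the oxidisable silane needed for a hydroxymethyl anion equivalent.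

Step 7
Reactants: 16 (5S)-5-(2-{[(tert-butyldimethylsilyl)oxy]methyl}prop-2-en-1-yl)furan-2(5H)-one; 18 (chloromethyl)dimethyl(propan-2-yloxy)silane
Product: 20 (4R,5S)-5-(2-{[(tert-butyldimethylsilyl)oxy]methyl}prop-2-en-1-yl)-4-{[dimethyl(propan-2-yloxy)silyl]methyl}oxolan-2-one, via silylmethyl Grignard reagent 19 (not isolated)
Conditions: 18, Mg, BrCH2CH2Br (cat.), THF, rt → 50 °C; CuBr·SMe2 (10 mol%), THF, −78 °C; 16, −78 → −30 °C; NH4Cl (aq)
Reagents that add atoms: none
Why: Copper-catalysed conjugate addition of the Grignard reagent delivers the C6 carbon to the butenolide face anti to the C8 side chain, setting C7 in the required 4,5-trans relationship.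

Step 8
Reactants: 20 (4R,5S)-5-(2-{[(tert-butyldimethylsilyl)oxy]methyl}prop-2-en-1-yl)-4-{[dimethyl(propan-2-yloxy)silyl]methyl}oxolan-2-one
Product: 21 (4S,5S)-5-(2-{[(tert-butyldimethylsilyl)oxy]methyl}prop-2-en-1-yl)-4-(hydroxymethyl)oxolan-2-one
Conditions: 30% H2O2, KF, KHCO3, THF/MeOH (1:1), rt
Reagents that add atoms: hydrogen peroxide, OO
Why: Tamao oxidation converts the C–Si bond into C–OH without touching either stereocentre, the alkene or the silyl ether.

Step 9
Reactants: 21 (4S,5S)-5-(2-{[(tert-butyldimethylsilyl)oxy]methyl}prop-2-en-1-yl)-4-(hydroxymethyl)oxolan-2-one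
Product: 22 (4R,5S)-5-(2-{[(tert-butyldimethylsilyl)oxy]methyl}prop-2-en-1-yl)-4-(iodomethyl)oxolan-2-one
Conditions: I2, PPh3, imidazole, CH2Cl2, 0 °C → rt
Reagents that add atoms: iodine, II
Why: Appel iodination of the primary alcohol gives the alkyl iodide needed for zinc insertion.

Step 10
Reactants: 23 methyl 2-hydroxy-2-methylpropanoate
Product: 24 methyl 2-methyl-2-[(triethylsilyl)oxy]propanoate
Conditions: Et3SiOTf, 2,6-lutidine, CH2Cl2, 0 °C
Reagents that add atoms: triethylsilyl trifluoromethanesulfonate, CC[Si](CC)(CC)OS(=O)(=O)C(F)(F)F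
Why: The silyl triflate silylates the hindered tertiary alcohol, which would otherwise interfere with esterification, the organozinc and the enolate chemistry.

Step 11
Reactants: 24 methyl 2-methyl-2-[(triethylsilyl)oxy]propanoate
Product: 25 2-methyl-2-[(triethylsilyl)oxy]propanoic acid
Conditions: LiOH·H2O, THF/MeOH/H2O, 40 °C; 1 M HCl to pH 4, 0 °C
Reagents that add atoms: lithium hydroxide, [Li+].[OH-]
Why: Saponification of the methyl ester leaves the base-stable tertiary silyl ether in place.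

Step 12
Reactants: 26 prop-2-yn-1-ol; 27 but-3-en-1-ylmagnesium bromide
Product: 30 (2Z)-2-(but-3-en-1-yl)-3-iodoprop-2-en-1-ol, via bromomagnesium propargyl oxide 28 (not isolated), via alkenylmagnesium chelate 29 (not isolated)
Conditions: 27 (2.4 equiv), CuI (10 mol%), Et2O/THF, −10 °C → rt; I2, THF, −40 → 0 °C; NH4Cl (aq)
Reagents that add atoms: iodine, II
Why: Copper-catalysed anti-carbomagnesiation of the propargylic alkoxide places the butenyl group on C4 and magnesium on C5 cis to the CH2O group (five-membered chelate), and iodinolysis with retention fixes the C4=C5 geometry of the target.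

Step 13
Reactants: 30 (2Z)-2-(but-3-en-1-yl)-3-iodoprop-2-en-1-ol; 25 2-methyl-2-[(triethylsilyl)oxy]propanoic acid
Product: 31 (2Z)-2-(but-3-en-1-yl)-3-iodoprop-2-en-1-yl 2-methyl-2-[(triethylsilyl)oxy]propanoate
Conditions: EDC·HCl, DMAP, CH2Cl2, 0 °C → rt
Reagents that add atoms: none
Why: Steglich esterification installs the C15 ester early; it has no α-hydrogen and is hindered, so it should survive the later organozinc, metathesis and enolate steps.

Step 14
Reactants: 22 (4R,5S)-5-(2-{[(tert-butyldimethylsilyl)oxy]methyl}prop-2-en-1-yl)-4-(iodomethyl)oxolan-2-one; 31 (2Z)-2-(but-3-en-1-yl)-3-iodoprop-2-en-1-yl 2-methyl-2-[(triethylsilyl)oxy]propanoate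
Product: 33 (2Z)-2-(but-3-en-1-yl)-4-[(2S,3R)-2-(2-{[(tert-butyldimethylsilyl)oxy]methyl}prop-2-en-1-yl)-5-oxooxolan-3-yl]but-2-en-1-yl 2-methyl-2-[(triethylsilyl)oxy]propanoate, via alkylzinc iodide 32 (not isolated)
Conditions: 22, Zn dust (activated with BrCH2CH2Br and Me3SiCl), LiCl, THF, 40 °C; then 31, PdCl2(dppf) (5 mol%), THF/DMA, 45 °C
Reagents that add atoms: none
Why: Zinc insertion into the primary C–I bond tolerates the lactone, and the Negishi cross-coupling joins C6 to C5 with retention of alkene geometry because zerovalent palladium inserts into the vinyl C–I bond faster than it ionises the hindered allylic ester.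

Step 15
Reactants: 33 (2Z)-2-(but-3-en-1-yl)-4-[(2S,3R)-2-(2-{[(tert-butyldimethylsilyl)oxy]methyl}prop-2-en-1-yl)-5-oxooxolan-3-yl]but-2-en-1-yl 2-methyl-2-[(triethylsilyl)oxy]propanoate
Product: 34 {(3aR,5Z,9E,11aS)-10-{[(tert-butyldimethylsilyl)oxy]methyl}-2-oxo-2,3,3a,4,7,8,11,11a-octahydrocyclodeca[b]furan-6-yl}methyl 2-methyl-2-[(triethylsilyl)oxy]propanoate
Conditions: RuCl2(=CHPh)(PCy3)(H2IMes) (second-generation Grubbs catalyst, 15 mol% in portions), 1,4-benzoquinone (20 mol%), PhMe (1 mM), 80 °C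
Reagents that add atoms: none
Why: Ring-closing metathesis starts at the terminal vinyl group and closes onto the 1,1-disubstituted alkene; in a ten-membered ring that already holds a trans alkene and a trans-fused lactone the new trisubstituted alkene is expected ring-cis (E by the sequence rules), and no stereocentre is touched.

Step 16
Reactants: 34 {(3aR,5Z,9E,11aS)-10-{[(tert-butyldimethylsilyl)oxy]methyl}-2-oxo-2,3,3a,4,7,8,11,11a-octahydrocyclodeca[b]furan-6-yl}methyl 2-methyl-2-[(triethylsilyl)oxy]propanoate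
Product: 38 {(3aR,5Z,9E,11aS)-10-{[(tert-butyldimethylsilyl)oxy]methyl}-3-methylidene-2-oxo-2,3,3a,4,7,8,11,11a-octahydrocyclodeca[b]furan-6-yl}methyl 2-methyl-2-[(triethylsilyl)oxy]propanoate, via lithium enolate 35 (not isolated), via Mannich base 36 (not isolated), via trimethylammonium iodide 37 (not isolated)
Conditions: LiN(i-Pr)2 (LDA, 1.2 equiv), THF, −78 °C; CH2=NMe2+ I− (3 equiv), −78 °C → rt; MeI, MeOH, rt; NaHCO3 (aq)/CH2Cl2, rt
Reagents that add atoms: N,N-dimethylmethyleneiminium iodide (Eschenmoser's salt), C=[N+](C)C.[I-]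
Why: Only the lactone has α-hydrogens, so its enolate undergoes Mannich aminomethylation, and quaternisation followed by E1cB elimination gives the exocyclic methylene without affecting C7 or C8.

Step 17
Reactants: 38 {(3aR,5Z,9E,11aS)-10-{[(tert-butyldimethylsilyl)oxy]methyl}-3-methylidene-2-oxo-2,3,3a,4,7,8,11,11a-octahydrocyclodeca[b]furan-6-yl}methyl 2-methyl-2-[(triethylsilyl)oxy]propanoate
Product: 39 [(3aR,5Z,9E,11aS)-10-(hydroxymethyl)-3-methylidene-2-oxo-2,3,3a,4,7,8,11,11a-octahydrocyclodeca[b]furan-6-yl]methyl 2-hydroxy-2-methylpropanoate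
Conditions: HF·pyridine, pyridine, THF, 0 °C → rt
Reagents that add atoms: none
Why: Buffered fluoride desilylation removes the primary silyl ether and the tertiary triethylsilyl ether in one operation without adding to the α-methylene lactone or cleaving the ester.

## Compound list

1 | 2-bromoprop-2-en-1-ol | C=C(Br)CO | starting material
2 | [(2-bromoprop-2-en-1-yl)oxy](tert-butyl)dimethylsilane | C=C(Br)CO[Si](C)(C)C(C)(C)C | intermediate
3 | (S)-2-(chloromethyl)oxirane ((S)-epichlorohydrin) | ClC[C@@H]1CO1 | starting material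
4 | {3-[(tert-butyldimethylsilyl)oxy]prop-1-en-2-yl}lithium | [Li]C(=C)CO[Si](C)(C)C(C)(C)C | intermediate
5 | lithium bis{3-[(tert-butyldimethylsilyl)oxy]prop-1-en-2-yl}cuprate | [Li+].C=C(CO[Si](C)(C)C(C)(C)C)[Cu-]C(=C)CO[Si](C)(C)C(C)(C)C | intermediate
6 | (2S)-4-{[(tert-butyldimethylsilyl)oxy]methyl}-1-chloropent-4-en-2-ol | ClC[C@@H](O)CC(=C)CO[Si](C)(C)C(C)(C)C | intermediate
7 | tert-butyldimethyl({2-[(2S)-oxiran-2-ylmethyl]prop-2-en-1-yl}oxy)silane | C1[C@@H](O1)CC(=C)CO[Si](C)(C)C(C)(C)C | intermediate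
8 | diphenyl diselenide | c1ccc(cc1)[Se][Se]c1ccccc1 | starting material
9 | bromoacetic acid | OC(=O)CBr | starting material
10 | sodium benzeneselenolate | [Na+].[Se-]c1ccccc1 | intermediate
11 | 2-(phenylselanyl)acetic acid | OC(=O)C[Se]c1ccccc1 | intermediate
12 | lithium 2-lithio-2-(phenylselanyl)acetate (dianion of 11) | [Li]C([Se]c1ccccc1)C(=O)O[Li] | intermediate
13 | (4S)-6-{[(tert-butyldimethylsilyl)oxy]methyl}-4-hydroxy-2-(phenylselanyl)hept-6-enoic acid (C2 epimers) | OC(=O)C([Se]c1ccccc1)C[C@@H](O)CC(=C)CO[Si](C)(C)C(C)(C)C | intermediate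
14 | (5S)-5-(2-{[(tert-butyldimethylsilyl)oxy]methyl}prop-2-en-1-yl)-3-(phenylselanyl)oxolan-2-one (C3 epimers) | O=C1O[C@@H](CC(=C)CO[Si](C)(C)C(C)(C)C)CC1[Se]c1ccccc1 | intermediate
15 | (5S)-3-(benzeneseleninyl)-5-(2-{[(tert-butyldimethylsilyl)oxy]methyl}prop-2-en-1-yl)oxolan-2-one (selenoxide of 14) | O=C1O[C@@H](CC(=C)CO[Si](C)(C)C(C)(C)C)CC1[Se](=O)c1ccccc1 | intermediate
16 | (5S)-5-(2-{[(tert-butyldimethylsilyl)oxy]methyl}prop-2-en-1-yl)furan-2(5H)-one | O=C1O[C@@H](CC(=C)CO[Si](C)(C)C(C)(C)C)C=C1 | intermediate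
17 | chloro(chloromethyl)dimethylsilane | ClC[Si](C)(C)Cl | starting material
18 | (chloromethyl)dimethyl(propan-2-yloxy)silane | ClC[Si](C)(C)OC(C)C | intermediate
19 | {[dimethyl(propan-2-yloxy)silyl]methyl}magnesium chloride | Cl[Mg]C[Si](C)(C)OC(C)C | intermediate
20 | (4R,5S)-5-(2-{[(tert-butyldimethylsilyl)oxy]methyl}prop-2-en-1-yl)-4-{[dimethyl(propan-2-yloxy)silyl]methyl}oxolan-2-one (4,5-trans) | O=C1O[C@@H](CC(=C)CO[Si](C)(C)C(C)(C)C)[C@H](C[Si](C)(C)OC(C)C)C1 | intermediate
21 | (4S,5S)-5-(2-{[(tert-butyldimethylsilyl)oxy]methyl}prop-2-en-1-yl)-4-(hydroxymethyl)oxolan-2-one (4,5-trans) | O=C1O[C@@H](CC(=C)CO[Si](C)(C)C(C)(C)C)[C@H](CO)C1 | intermediate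
22 | (4R,5S)-5-(2-{[(tert-butyldimethylsilyl)oxy]methyl}prop-2-en-1-yl)-4-(iodomethyl)oxolan-2-one (4,5-trans) | O=C1O[C@@H](CC(=C)CO[Si](C)(C)C(C)(C)C)[C@H](CI)C1 | intermediate
23 | methyl 2-hydroxy-2-methylpropanoate | COC(=O)C(C)(C)O | starting material
24 | methyl 2-methyl-2-[(triethylsilyl)oxy]propanoate | COC(=O)C(C)(C)O[Si](CC)(CC)CC | intermediate
25 | 2-methyl-2-[(triethylsilyl)oxy]propanoic acid | OC(=O)C(C)(C)O[Si](CC)(CC)CC | intermediate
26 | prop-2-yn-1-ol | C#CCO | starting material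
27 | but-3-en-1-ylmagnesium bromide (commercial THF solution) | C=CCC[Mg]Br | starting material
28 | bromomagnesium prop-2-yn-1-olate | C#CCO[Mg]Br | intermediate
29 | bromo[(1Z)-2-{[(bromomagnesio)oxy]methyl}hexa-1,5-dien-1-yl]magnesium | Br[Mg]/C=C(/CCC=C)CO[Mg]Br | intermediate
30 | (2Z)-2-(but-3-en-1-yl)-3-iodoprop-2-en-1-ol | I/C=C(/CCC=C)CO | intermediate
31 | (2Z)-2-(but-3-en-1-yl)-3-iodoprop-2-en-1-yl 2-methyl-2-[(triethylsilyl)oxy]propanoate | I/C=C(/CCC=C)COC(=O)C(C)(C)O[Si](CC)(CC)CC | intermediate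
32 | iodo{[(2S,3R)-2-(2-{[(tert-butyldimethylsilyl)oxy]methyl}prop-2-en-1-yl)-5-oxooxolan-3-yl]methyl}zinc | O=C1O[C@@H](CC(=C)CO[Si](C)(C)C(C)(C)C)[C@H](C[Zn]I)C1 | intermediate
33 | (2Z)-2-(but-3-en-1-yl)-4-[(2S,3R)-2-(2-{[(tert-butyldimethylsilyl)oxy]methyl}prop-2-en-1-yl)-5-oxooxolan-3-yl]but-2-en-1-yl 2-methyl-2-[(triethylsilyl)oxy]propanoate | O=C1O[C@@H](CC(=C)CO[Si](C)(C)C(C)(C)C)[C@H](C/C=C(/CCC=C)COC(=O)C(C)(C)O[Si](CC)(CC)CC)C1 | intermediate
34 | {(3aR,5Z,9E,11aS)-10-{[(tert-butyldimethylsilyl)oxy]methyl}-2-oxo-2,3,3a,4,7,8,11,11a-octahydrocyclodeca[b]furan-6-yl}methyl 2-methyl-2-[(triethylsilyl)oxy]propanoate | C1C(=O)O[C@H]2C/C(CO[Si](C)(C)C(C)(C)C)=C\CC/C(COC(=O)C(C)(C)O[Si](CC)(CC)CC)=C/C[C@H]12 | intermediate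
35 | lithium enolate of 34 (O-lithio ketene acetal, C11=C12) | C1=C(O[Li])O[C@H]2C/C(CO[Si](C)(C)C(C)(C)C)=C\CC/C(COC(=O)C(C)(C)O[Si](CC)(CC)CC)=C/C[C@H]12 | intermediate
36 | 3-[(dimethylamino)methyl] derivative of 34 (Mannich base, C3 epimers) | CN(C)CC1C(=O)O[C@H]2C/C(CO[Si](C)(C)C(C)(C)C)=C\CC/C(COC(=O)C(C)(C)O[Si](CC)(CC)CC)=C/C[C@H]12 | intermediate
37 | 3-[(trimethylammonio)methyl] derivative of 34, iodide | C[N+](C)(C)CC1C(=O)O[C@H]2C/C(CO[Si](C)(C)C(C)(C)C)=C\CC/C(COC(=O)C(C)(C)O[Si](CC)(CC)CC)=C/C[C@H]12.[I-] | intermediate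
38 | {(3aR,5Z,9E,11aS)-10-{[(tert-butyldimethylsilyl)oxy]methyl}-3-methylidene-2-oxo-2,3,3a,4,7,8,11,11a-octahydrocyclodeca[b]furan-6-yl}methyl 2-methyl-2-[(triethylsilyl)oxy]propanoate | C=C1C(=O)O[C@H]2C/C(CO[Si](C)(C)C(C)(C)C)=C\CC/C(COC(=O)C(C)(C)O[Si](CC)(CC)CC)=C/C[C@H]12 | intermediate
39 | [(3aR,5Z,9E,11aS)-10-(hydroxymethyl)-3-methylidene-2-oxo-2,3,3a,4,7,8,11,11a-octahydrocyclodeca[b]furan-6-yl]methyl 2-hydroxy-2-methylpropanoate | C=C1C(=O)O[C@H]2C/C(CO)=C\CC/C(COC(=O)C(C)(C)O)=C/C[C@H]12 | target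

## Step count and risks

Total step count: 17.
Longest linear sequence: 11 steps (1, 2, 4, 5, 7, 8, 9, 14, 15, 16, 17). The side branches are steps 3, 6, 10–11 and 12–13.

Steps most likely to fail:

- **Step 15 (ring-closing metathesis).** Closing a strained ten-membered ring onto a 1,1-disubstituted alkene may give dimers or no closure. The fallback sets out from 33 and comes back at 34. The lactone of 33 is opened with MeNH(OMe)·HCl/AlMe3 (CH2Cl2, 0 °C) to the seco hydroxy Weinreb amide F1. Its C8 hydroxyl is capped with Et3SiOTf/2,6-lutidine to give the silyl ether F2. The metathesis is then run on this seco diene, which is no longer held by the trans-fused lactone, to give the ten-membered carbocyclic amide F3. PPTS in MeOH removes the secondary silyl ether and the γ-hydroxy amide relactonises with loss of MeNHOMe to 34.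

- **Step 14 (Negishi coupling).** Zinc insertion next to a pendant alkene and coupling beside an allylic ester may give cyclised or allylic-substitution by-products. The fallback sets out from 22 and 31 and comes back at 33. The two iodides are joined directly by nickel-catalysed reductive cross-electrophile coupling, with no preformed organometallic (NiI2, 4,4′-di-tert-butyl-2,2′-bipyridine, Mn powder, DMA, rt). No compound outside the list is made (F0).

- **Step 7 (conjugate addition).** The silylmethyl group may transfer poorly from copper, or 1,2-addition may compete. The fallback sets out from 16 and comes back at 21. Benzophenone-sensitised photochemical addition of methanol (MeOH, Ph2CO, 350 nm) adds a hydroxymethyl radical to C7 anti to the C8 side chain and gives 21 directly, by-passing 20. No compound outside the list is made (F0).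

## Further compounds

F0 | step 7 | none | none
F0 | step 14 | none | none
F1 | step 15 | N-methoxy-N-methyl amide from opening the lactone of 33 at C12–O (free C8–OH; C7 and C8 configured as in 33; (3R,4S) in the hept-6-enamide chain) | CON(C)C(=O)C[C@@H](C/C=C(/CCC=C)COC(=O)C(C)(C)O[Si](CC)(CC)CC)[C@@H](O)CC(=C)CO[Si](C)(C)C(C)(C)C
F2 | step 15 | C8 triethylsilyl ether of F1 | CON(C)C(=O)C[C@@H](C/C=C(/CCC=C)COC(=O)C(C)(C)O[Si](CC)(CC)CC)[C@@H](O[Si](CC)(CC)CC)CC(=C)CO[Si](C)(C)C(C)(C)C
F3 | step 15 | ten-membered carbocycle from ring closure of F2 (C1=C10 ring-cis, C4=C5 ring-trans; C7 bears CH2C(=O)N(OMe)Me, C8 bears OSiEt3; C7 and C8 configured as in 33) | CON(C)C(=O)C[C@H]1C/C=C(COC(=O)C(C)(C)O[Si](CC)(CC)CC)/CC/C=C(CO[Si](C)(C)C(C)(C)C)\C[C@@H]1O[Si](CC)(CC)CC
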